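Remark on the chemistry: the target has no stereocentre and no stereogenic double bond (each prenyl alkene ends in two methyl groups), so names and SMILES carry no stereodescriptors.

## The problem

The target 20 is quercetin (1) with a 3-methylbut-2-enyl (prenyl) group on C6 and on C8, the only two unsubstituted carbons of ring A. The fused skeleton (ring A, pyranone ring C, ring B at C2) and all seven oxygens are already present in 1, so the carbon problem is two aryl–C5 attachments. With no stereocentre to set, the whole task is regio- and chemoselectivity. Direct prenylation of the polyphenol is not an answer: O- competes with C-alkylation, C6 with C8, and overalkylation follows. The five hydroxyls differ in acidity and hydrogen bonding (7-OH most acidic, 3-OH next, 5-OH chelated to C4=O, 3',4'-OH a catechol), which allows them to be handled in a fixed order. Three sensitivities limit the choice of reagents: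

- A prenyl alkene flanked by free phenols is protonated to a tertiary cation and trapped as a 2,2-dimethylchroman, so acid must not meet the prenylated ring A.
- The electron-rich flavonol with a free catechol is oxidised in aerated base.
- The alkenes exclude hydrogenolysis.

The feature that makes the key step possible is that in each side chain the C=C bond lies two carbons from ring A and is trisubstituted with a symmetric terminus. It can therefore be made from a terminal allyl group by exchanging =CH2 for =C(CH3)2. Allyl groups reach C6 and C8 by [3,3] shift from O5 and O7, and an allyl group, unlike a prenyl group, is unchanged by the transposition of that shift.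

## Retrosynthesis

**20 from 19.** The last cut is at the five aryl ester C–O bonds, giving the pentaacetate 19. Esters are chosen because they fall to ammonia without acid and without hydrogen. Acetal masks would need acid on a ring A that carries two prenyl groups beside phenols, and benzyl-type masks would need hydrogenolysis. The forward step only has to exclude air.

**19 from 15 and 16.** The two trisubstituted C=C bonds are cut, giving the diallyl pentaacetate 15 and 2-methylbut-2-ene (16). The neighbouring cut at the aryl–CH2 bonds would mean C-prenylation of a phloroglucinol-type ring, with no control between oxygen, C6 and C8. A [3,3] shift of prenyl ethers would deliver 1,1-dimethylallyl groups instead. The cut shortens each side chain to an allyl group that a Claisen rearrangement can place. The forward reaction must exchange both terminal alkenes, each flanked by two ortho substituents, without homocoupling or double-bond migration.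

**15 from 13 from 11.** The protecting groups are exchanged here. Acetylation with acetic anhydride (14) leads back to the pentaol 13, and aqueous acetic acid leads back to the ketal/methoxymethyl ether 11. The one unavoidable acid step (the diphenylmethylene ketal has no other alkene-compatible removal) is placed where the side chains are still allyl groups, whose protonation would give only secondary cations. Running the exchange on 11 and deprotecting afterwards would save two steps but would end with hot acid on two prenyl groups flanked by phenols. That ordering is rejected.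

**11 from 8.** The C6–CH2 and C8–CH2 bonds are cut, giving the 5,7-bis(allyl ether) 8. A double aromatic Claisen rearrangement needs no reagent and no halogenated arene, unlike a cross-coupling. The precursor has no carbon substituent on ring A beyond those of 1. The forward step must tolerate about 200 °C, and it cannot give a wrong isomer because ring A has only two free carbons.

**8 from 7, 5, 3 and 1.** The O–C bonds are cut in reverse order of hydroxyl reactivity:

- The 5-O-allyl ether comes from 7 and allyl bromide (4).
- The 3-O-methoxymethyl ether comes from 5 and chloromethyl methyl ether (6).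
- The 7-O-allyl ether comes from 3 and 4.
- The catechol ketal 3 comes from 1 and dichlorodiphenylmethane (2).

O3 must not carry an allyl group, since a 3-O-allyl flavonol would shift it to C2. The methoxymethyl group survives base and heat and leaves in the same acid step as the ketal.

## Roads not taken

**Alternative 1:** Ring B would be built by a thermal Diels–Alder reaction, cutting C1'–C2' and C5'–C6'. The 2-ethynylchromone A2 and 2,3-bis(trimethylsilyloxy)buta-1,3-diene A3 would give the cyclohexa-1,4-diene A1.
- Merits: the diene is symmetric, so there is no regiochemistry to control. The catechol oxygens arrive masked, and ring B could be varied late.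
- Weak points: A2 is a fully substituted, doubly prenylated chromone with an alkyne at C2 and needs a long synthesis of its own. A1 is not yet aromatic, so a dehydrogenation must be done beside two prenyl groups and two hydrolysis-prone silyl enol ethers. Three methoxymethyl groups must then be removed with acid next to the prenyl groups.
- Comparison: this road is better for analogues in ring B and needs no differentiation of the hydroxyls of 1. The chosen plan sets against this that the whole skeleton is bought as 1, and that the prenyl alkenes exist only in 19 and 20, where they meet neither acid nor oxidant.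

**Alternative 2:** Ring A would be folded biomimetically, cutting C4a–C5. Mg(OMe)2 in methanol would open the diprenyl hydroxypyrone A5 to a triketo ester, which would close by Claisen condensation to the acylphloroglucinol A4.
- Merits: the prenyl groups sit on carbon before ring A exists, so C6/C8 regiochemistry never arises. A4 is symmetric, so either ortho hydroxyl can later close ring C, and the key step is mild.
- Weak points: A5 must itself be assembled and C-prenylated twice, which raises the O- versus C-alkylation problem again. From A4 rings C and B are still to be built by acylation, rearrangement and cyclodehydration, the last usually under acid with the prenyl groups present. The acetal protecting groups again call for an acidic endgame.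
- Comparison: this road is better in that placement of the side chains is inherent and needs no selective etherification. The chosen plan sets against this that the Claisen step is equally unambiguous, since only C6 and C8 are free, and that rings B and C with the C3 oxygen come ready-made in 1.

**Alternative 3:** Ring C would be closed at C2=C3 by an intramolecular ester Wittig reaction. Heating the keto-ylide ester A7 would expel triphenylphosphine oxide and give the flavone A6.
- Merits: the closure is neutral and thermal, so the prenyl groups are safe in that step. The route is convergent between a ring A ketone and a ring B acid.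
- Weak points: A6 lacks the C3 hydroxyl. The target is a flavonol, so C3 would have to be oxygenated late in the presence of two electron-rich trisubstituted alkenes, which the usual electrophilic oxidants attack first. A7 requires the three hydroxyls of a diprenylated acylphloroglucinol to be differentiated. Four methoxymethyl groups must finally be removed with acid beside the prenyl groups.
- Comparison: the ring-forming step is gentler than the 200 °C rearrangement of step 5, and no hydroxyl of 1 has to be told from another. The chosen plan sets against this that the C3 oxidation level is correct from the start and the prenyl groups are carried through only one further step.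

Key step: step 8

## Route

Step 1
Reactants: 1 quercetin; 2 dichlorodiphenylmethane
Product: 3 2-(2,2-diphenyl-1,3-benzodioxol-5-yl)-3,5,7-trihydroxychromen-4-one
Conditions: Ph2CCl2 (1.5 equiv), Ph2O, 175 °C, 30 min
Reagents that add atoms: dichlorodiphenylmethane, ClC(Cl)(c1ccccc1)c1ccccc1
Why: Catechol ketalisation by double substitution at the gem-dichloride (through the chlorodiphenylmethyl ether and a diphenyl-stabilised oxocarbenium ion), with HCl leaving the hot melt. Only the vicinal 3',4'-hydroxyls can close a five-membered 1,3-benzodioxole, so the 3-, 5- and 7-hydroxyls stay free.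

Step 2
Reactants: 3 2-(2,2-diphenyl-1,3-benzodioxol-5-yl)-3,5,7-trihydroxychromen-4-one; 4 allyl bromide
Product: 5 2-(2,2-diphenyl-1,3-benzodioxol-5-yl)-3,5-dihydroxy-7-(prop-2-enyloxy)chromen-4-one
Conditions: allyl bromide (1.05 equiv), K2CO3 (1.1 equiv), DMF, 0 °C to rt
Reagents that add atoms: allyl bromide, C=CCBr
Why: Williamson etherification. The 7-hydroxyl is the most acidic one left (vinylogous acid para to C4=O) and is not hydrogen-bonded to the carbonyl, so one equivalent of base and halide should etherify O7 before O3 and long before the chelated O5.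

Step 3
Reactants: 5 2-(2,2-diphenyl-1,3-benzodioxol-5-yl)-3,5-dihydroxy-7-(prop-2-enyloxy)chromen-4-one; 6 chloromethyl methyl ether
Product: 7 2-(2,2-diphenyl-1,3-benzodioxol-5-yl)-5-hydroxy-3-(methoxymethoxy)-7-(prop-2-enyloxy)chromen-4-one
Conditions: MOMCl (1.5 equiv), K2CO3, acetone, reflux
Reagents that add atoms: chloromethyl methyl ether, COCCl
Why: O-alkylation of the enolic 3-hydroxyl by the oxocarbenium-like electrophile. The 5-hydroxyl, locked in a six-membered hydrogen bond to C4=O, is not touched by carbonate in acetone, which is the established selectivity pattern of this ketal.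

Step 4
Reactants: 7 2-(2,2-diphenyl-1,3-benzodioxol-5-yl)-5-hydroxy-3-(methoxymethoxy)-7-(prop-2-enyloxy)chromen-4-one; 4 allyl bromide
Product: 8 2-(2,2-diphenyl-1,3-benzodioxol-5-yl)-3-(methoxymethoxy)-5,7-bis(prop-2-enyloxy)chromen-4-one
Conditions: allyl bromide (3 equiv), K2CO3, DMF, 60 °C
Reagents that add atoms: allyl bromide, C=CCBr
Why: Williamson etherification of the chelated 5-hydroxyl, which needs excess halide, a dipolar aprotic solvent and heat. No other nucleophilic site remains, and the acetal and ketal are stable to base.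

Step 5
Reactants: 8 2-(2,2-diphenyl-1,3-benzodioxol-5-yl)-3-(methoxymethoxy)-5,7-bis(prop-2-enyloxy)chromen-4-one
Product: 11 2-(2,2-diphenyl-1,3-benzodioxol-5-yl)-5,7-dihydroxy-3-(methoxymethoxy)-6,8-bis(prop-2-enyl)chromen-4-one, via 8-allyl-7-hydroxy 5-allyl ether 9 (not isolated), via 6-allyl-5-hydroxy 7-allyl ether 10 (not isolated)
Conditions: PhNEt2, 200 °C, Ar, sealed tube
Reagents that add atoms: none
Why: Double aromatic Claisen rearrangement, each a [3,3]-sigmatropic shift followed by tautomerisation of the dienone. Whichever ether moves first, and even if the O7 group enters C6 (the O5 group then reaches C8 by ortho shift to the blocked carbon and Cope shift), only C6 and C8 can accept the groups, and an allyl group is unchanged by the transposition. The amine solvent buffers the new phenols against ring closure onto the alkenes.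

Step 6
Reactants: 11 2-(2,2-diphenyl-1,3-benzodioxol-5-yl)-5,7-dihydroxy-3-(methoxymethoxy)-6,8-bis(prop-2-enyl)chromen-4-one
Product: 13 2-(3,4-dihydroxyphenyl)-3,5,7-trihydroxy-6,8-bis(prop-2-enyl)chromen-4-one (6,8-diallylquercetin), via 3-hydroxy ketal 12 (not isolated)
Conditions: AcOH/H2O (4:1), 100 °C
Reagents that add atoms: none
Why: Acid hydrolysis of the methoxymethyl acetal, then of the diaryl ketal through the diphenyl-stabilised cation, which leaves as benzophenone. The side chains are still terminal allyl groups, whose protonation would give only secondary cations, so they should survive where prenyl groups would cyclise. C6 and C8 are blocked, so the released formaldehyde finds no nucleophilic position on ring A.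

Step 7
Reactants: 13 2-(3,4-dihydroxyphenyl)-3,5,7-trihydroxy-6,8-bis(prop-2-enyl)chromen-4-one; 14 acetic anhydride
Product: 15 [2-(3,4-diacetyloxyphenyl)-5,7-diacetyloxy-4-oxo-6,8-bis(prop-2-enyl)chromen-3-yl] acetate
Conditions: Ac2O, pyridine, DMAP (cat.), rt to 50 °C
Reagents that add atoms: acetic anhydride, CC(=O)OC(C)=O
Why: DMAP-catalysed acylation through the N-acetylpyridinium ion esterifies all five hydroxyls, the chelated 5-hydroxyl included. The esters make the substrate soluble in CH2Cl2, mask the catechol and the 3-hydroxy-4-keto chelating site from ruthenium, and can be removed later without acid.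

Step 8
Reactants: 15 [2-(3,4-diacetyloxyphenyl)-5,7-diacetyloxy-4-oxo-6,8-bis(prop-2-enyl)chromen-3-yl] acetate; 16 2-methylbut-2-ene
Product: 19 [2-(3,4-diacetyloxyphenyl)-5,7-diacetyloxy-6,8-bis(3-methylbut-2-enyl)-4-oxochromen-3-yl] acetate, via 8-prenyl-6-allyl pentaacetate 17 (not isolated), via 6-prenyl-8-allyl pentaacetate 18 (not isolated)
Conditions: second-generation Grubbs catalyst RuCl2(=CHPh)(PCy3)(H2IMes) (10 mol%), 1,4-benzoquinone (10 mol%), 2-methylbut-2-ene/CH2Cl2 (1:1), 40 °C, sealed tube
Reagents that add atoms: 2-methylbut-2-ene, CC=C(C)C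
Why: Olefin cross-metathesis by the Chauvin mechanism: after loss of PCy3 the ruthenium alkylidene adds [2+2] to a terminal allyl C=C, the ruthenacyclobutane opens to an ArCH2CH=Ru species, and this adds to 2-methylbut-2-ene so that cycloreversion puts the isopropylidene end on the side chain and leaves Ru=CHCH3, which expels propene on the next allyl group. The closest known reaction type is the conversion of Claisen-derived ortho-allylphenols and their acetates into prenyl arenes with 2-methylbut-2-ene and the second-generation Grubbs catalyst, standard in flavonoid and xanthone synthesis. No ring is closed and no stereocentre is formed, and the new alkenes carry two identical methyl groups, so there is no geometry to control. The selectivity needed is cross- over self-metathesis and complete exchange at both sites: the large excess of 2-methylbut-2-ene, which does not homodimerise productively, drives both, and the trisubstituted prenyl alkene is too hindered to re-enter the cycle, so it is the kinetic sink. Chains that pick up the ethylidene end (but-2-enyl) are still disubstituted alkenes and are processed again. Ring closure between the C6 and C8 chains is impossible, because it would bridge meta positions of ring A with four carbons. The C2=C3 enol acetate is tetrasubstituted and electron-poor and the arenes are inert, and benzoquinone intercepts ruthenium hydrides that would move a double bond into conjugation with ring A.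

Step 9
Reactants: 19 [2-(3,4-diacetyloxyphenyl)-5,7-diacetyloxy-6,8-bis(3-methylbut-2-enyl)-4-oxochromen-3-yl] acetate
Product: 20 2-(3,4-dihydroxyphenyl)-3,5,7-trihydroxy-6,8-bis(3-methylbut-2-enyl)chromen-4-one
Conditions: NH3 (7 M in MeOH), degassed, Ar, 0 °C to rt; evaporate
Reagents that add atoms: none
Why: Aminolysis of the five aryl acetates by addition–elimination, the phenoxides being good leaving groups. No acid is present, so the prenyl groups cannot cyclise onto the flanking phenols; air is excluded because the flavonol polyphenolate is oxidised by oxygen; the volatile reagent is removed by evaporation, so no acidic quench is needed.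

## Compound list

1 | quercetin, 2-(3,4-dihydroxyphenyl)-3,5,7-trihydroxychromen-4-one | O=c1c(O)c(-c2ccc(O)c(O)c2)oc2cc(O)cc(O)c12 | starting material
2 | dichlorodiphenylmethane | ClC(Cl)(c1ccccc1)c1ccccc1 | starting material
3 | 2-(2,2-diphenyl-1,3-benzodioxol-5-yl)-3,5,7-trihydroxychromen-4-one | O=c1c(O)c(-c2ccc3OC(c4ccccc4)(c4ccccc4)Oc3c2)oc2cc(O)cc(O)c12 | intermediate
4 | allyl bromide (3-bromoprop-1-ene) | C=CCBr | starting material
5 | 2-(2,2-diphenyl-1,3-benzodioxol-5-yl)-3,5-dihydroxy-7-(prop-2-enyloxy)chromen-4-one | C=CCOc1cc(O)c2c(=O)c(O)c(-c3ccc4OC(c5ccccc5)(c5ccccc5)Oc4c3)oc2c1 | intermediate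
6 | chloromethyl methyl ether | COCCl | starting material
7 | 2-(2,2-diphenyl-1,3-benzodioxol-5-yl)-5-hydroxy-3-(methoxymethoxy)-7-(prop-2-enyloxy)chromen-4-one | C=CCOc1cc(O)c2c(=O)c(OCOC)c(-c3ccc4OC(c5ccccc5)(c5ccccc5)Oc4c3)oc2c1 | intermediate
8 | 2-(2,2-diphenyl-1,3-benzodioxol-5-yl)-3-(methoxymethoxy)-5,7-bis(prop-2-enyloxy)chromen-4-one | C=CCOc1cc(OCC=C)c2c(=O)c(OCOC)c(-c3ccc4OC(c5ccccc5)(c5ccccc5)Oc4c3)oc2c1 | intermediate
9 | 2-(2,2-diphenyl-1,3-benzodioxol-5-yl)-7-hydroxy-3-(methoxymethoxy)-8-(prop-2-enyl)-5-(prop-2-enyloxy)chromen-4-one | C=CCOc1cc(O)c(CC=C)c2oc(-c3ccc4OC(c5ccccc5)(c5ccccc5)Oc4c3)c(OCOC)c(=O)c12 | intermediate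
10 | 2-(2,2-diphenyl-1,3-benzodioxol-5-yl)-5-hydroxy-3-(methoxymethoxy)-6-(prop-2-enyl)-7-(prop-2-enyloxy)chromen-4-one | C=CCOc1cc2oc(-c3ccc4OC(c5ccccc5)(c5ccccc5)Oc4c3)c(OCOC)c(=O)c2c(O)c1CC=C | intermediate
11 | 2-(2,2-diphenyl-1,3-benzodioxol-5-yl)-5,7-dihydroxy-3-(methoxymethoxy)-6,8-bis(prop-2-enyl)chromen-4-one | C=CCc1c(O)c(CC=C)c2oc(-c3ccc4OC(c5ccccc5)(c5ccccc5)Oc4c3)c(OCOC)c(=O)c2c1O | intermediate
12 | 2-(2,2-diphenyl-1,3-benzodioxol-5-yl)-3,5,7-trihydroxy-6,8-bis(prop-2-enyl)chromen-4-one | C=CCc1c(O)c(CC=C)c2oc(-c3ccc4OC(c5ccccc5)(c5ccccc5)Oc4c3)c(O)c(=O)c2c1O | intermediate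
13 | 2-(3,4-dihydroxyphenyl)-3,5,7-trihydroxy-6,8-bis(prop-2-enyl)chromen-4-one | C=CCc1c(O)c(CC=C)c2oc(-c3ccc(O)c(O)c3)c(O)c(=O)c2c1O | intermediate
14 | acetic anhydride | CC(=O)OC(C)=O | starting material
15 | [2-(3,4-diacetyloxyphenyl)-5,7-diacetyloxy-4-oxo-6,8-bis(prop-2-enyl)chromen-3-yl] acetate | C=CCc1c(OC(C)=O)c(CC=C)c2oc(-c3ccc(OC(C)=O)c(OC(C)=O)c3)c(OC(C)=O)c(=O)c2c1OC(C)=O | intermediate
16 | 2-methylbut-2-ene | CC=C(C)C | starting material
17 | [2-(3,4-diacetyloxyphenyl)-5,7-diacetyloxy-8-(3-methylbut-2-enyl)-4-oxo-6-(prop-2-enyl)chromen-3-yl] acetate | C=CCc1c(OC(C)=O)c(CC=C(C)C)c2oc(-c3ccc(OC(C)=O)c(OC(C)=O)c3)c(OC(C)=O)c(=O)c2c1OC(C)=O | intermediate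
18 | [2-(3,4-diacetyloxyphenyl)-5,7-diacetyloxy-6-(3-methylbut-2-enyl)-4-oxo-8-(prop-2-enyl)chromen-3-yl] acetate | CC(C)=CCc1c(OC(C)=O)c(CC=C)c2oc(-c3ccc(OC(C)=O)c(OC(C)=O)c3)c(OC(C)=O)c(=O)c2c1OC(C)=O | intermediate
19 | [2-(3,4-diacetyloxyphenyl)-5,7-diacetyloxy-6,8-bis(3-methylbut-2-enyl)-4-oxochromen-3-yl] acetate | CC(C)=CCc1c(OC(C)=O)c(CC=C(C)C)c2oc(-c3ccc(OC(C)=O)c(OC(C)=O)c3)c(OC(C)=O)c(=O)c2c1OC(C)=O | intermediate
20 | 2-(3,4-dihydroxyphenyl)-3,5,7-trihydroxy-6,8-bis(3-methylbut-2-enyl)chromen-4-one | CC(C)=CCc1c(O)c(CC=C(C)C)c2oc(-c3ccc(O)c(O)c3)c(O)c(=O)c2c1O | target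

## Step count and least certain steps

Total: 9 steps. Longest linear sequence: 9 steps, from quercetin (1) to 20.

**Step 8 (key step).** The most likely failures are incomplete exchange at the C6 allyl group, which sits between two acetoxy groups, and migration of a terminal double bond into conjugation with ring A by ruthenium hydrides formed as the catalyst decays. Exchange of the migrated alkene would then give side chains one carbon too short. Fallback: the classical two-step conversion of allyl into prenyl without metathesis, setting out from 15. Lemieux–Johnson cleavage (OsO4 cat., NaIO4, 2,6-lutidine, dioxane/H2O) should give the bis(arylacetaldehyde) [2-(3,4-diacetyloxyphenyl)-5,7-diacetyloxy-4-oxo-6,8-bis(2-oxoethyl)chromen-3-yl] acetate F1. Wittig olefination with isopropylidenetriphenylphosphorane (from isopropyltriphenylphosphonium iodide and KN(SiMe3)2, THF, −78 °C) would then install both isopropylidene ends. Any acetate stripped by the ylide would be restored with Ac2O/pyridine, and the route is rejoined at 19.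

**Step 5.** The rearrangement may stall after one shift, or the long exposure to 200 °C may cost the methoxymethyl group, cleave the peri 5-O-allyl ether or close an ortho-allylphenol onto its alkene. Fallback: introduce the groups one at a time and never use a 5-O-allyl ether (this also bypasses step 4), setting out from 7. Heating 7 (PhNEt2, 190 °C) should move the O7 group to C8, giving 2-(2,2-diphenyl-1,3-benzodioxol-5-yl)-5,7-dihydroxy-3-(methoxymethoxy)-8-(prop-2-enyl)chromen-4-one F2, possibly with the C6 isomer 2-(2,2-diphenyl-1,3-benzodioxol-5-yl)-5,7-dihydroxy-3-(methoxymethoxy)-6-(prop-2-enyl)chromen-4-one F3. Allyl bromide (4) and K2CO3 in DMF at rt would re-etherify only the unchelated 7-hydroxyl, giving 2-(2,2-diphenyl-1,3-benzodioxol-5-yl)-5-hydroxy-3-(methoxymethoxy)-8-(prop-2-enyl)-7-(prop-2-enyloxy)chromen-4-one F4 from F2 and compound 10 from F3. A second heating sends the new group to the one remaining ortho carbon in either isomer, and both converge on 11.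

**Step 2.** The 3-hydroxyl is only a little less acidic than the 7-hydroxyl, so etherification may spill over to O3, and a 3-O-allyl group would later shift to C2. Fallback: a sequence that only ever has to tell the chelated O5 from the rest, setting out from 3. The steps would be:

- Excess MOMCl/K2CO3 in acetone masks O3 and O7 together, giving 2-(2,2-diphenyl-1,3-benzodioxol-5-yl)-5-hydroxy-3,7-bis(methoxymethoxy)chromen-4-one F5.
- Allylation of O5 (4, K2CO3, DMF, 60 °C) gives 2-(2,2-diphenyl-1,3-benzodioxol-5-yl)-3,7-bis(methoxymethoxy)-5-(prop-2-enyloxy)chromen-4-one F6.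
- Claisen rearrangement to C6 gives 2-(2,2-diphenyl-1,3-benzodioxol-5-yl)-5-hydroxy-3,7-bis(methoxymethoxy)-6-(prop-2-enyl)chromen-4-one F7.
- A second O5 allylation gives 2-(2,2-diphenyl-1,3-benzodioxol-5-yl)-3,7-bis(methoxymethoxy)-6-(prop-2-enyl)-5-(prop-2-enyloxy)chromen-4-one F8.
- A para-Claisen rearrangement (ortho shift to the blocked C6, then Cope shift to C8) gives 2-(2,2-diphenyl-1,3-benzodioxol-5-yl)-5-hydroxy-3,7-bis(methoxymethoxy)-6,8-bis(prop-2-enyl)chromen-4-one F9.
- The conditions of step 6 then remove both acetals and the ketal, and the route is rejoined at 13.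

**Step 9.** If air enters, the electron-rich flavonol polyphenolate may be degraded by autoxidation at C2–C3, and the doubly flanked 7-acetate may be slow to cleave. Fallback: carry silyl ethers instead of esters through the metathesis and release them with buffered fluoride, setting out from 13. The steps would be:

- TBSCl/imidazole in DMF should silylate all but the chelated, flanked 5-hydroxyl, giving 3,7-bis[tert-butyl(dimethyl)silyloxy]-2-[3,4-bis[tert-butyl(dimethyl)silyloxy]phenyl]-5-hydroxy-6,8-bis(prop-2-enyl)chromen-4-one F10.
- Cross-metathesis with 16 under the conditions of step 8 gives 3,7-bis[tert-butyl(dimethyl)silyloxy]-2-[3,4-bis[tert-butyl(dimethyl)silyloxy]phenyl]-5-hydroxy-6,8-bis(3-methylbut-2-enyl)chromen-4-one F11.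
- Bu4NF buffered with AcOH in THF at 0 °C returns the route at 20.

## Further compounds

F1 | step 8 | [2-(3,4-diacetyloxyphenyl)-5,7-diacetyloxy-4-oxo-6,8-bis(2-oxoethyl)chromen-3-yl] acetate | O=CCc1c(OC(C)=O)c(CC=O)c2oc(-c3ccc(OC(C)=O)c(OC(C)=O)c3)c(OC(C)=O)c(=O)c2c1OC(C)=O
F2 | step 5 | 2-(2,2-diphenyl-1,3-benzodioxol-5-yl)-5,7-dihydroxy-3-(methoxymethoxy)-8-(prop-2-enyl)chromen-4-one | C=CCc1c(O)cc(O)c2c(=O)c(OCOC)c(-c3ccc4OC(c5ccccc5)(c5ccccc5)Oc4c3)oc12
F3 | step 5 | 2-(2,2-diphenyl-1,3-benzodioxol-5-yl)-5,7-dihydroxy-3-(methoxymethoxy)-6-(prop-2-enyl)chromen-4-one | C=CCc1c(O)cc2oc(-c3ccc4OC(c5ccccc5)(c5ccccc5)Oc4c3)c(OCOC)c(=O)c2c1O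
F4 | step 5 | 2-(2,2-diphenyl-1,3-benzodioxol-5-yl)-5-hydroxy-3-(methoxymethoxy)-8-(prop-2-enyl)-7-(prop-2-enyloxy)chromen-4-one | C=CCOc1cc(O)c2c(=O)c(OCOC)c(-c3ccc4OC(c5ccccc5)(c5ccccc5)Oc4c3)oc2c1CC=C
F5 | step 2 | 2-(2,2-diphenyl-1,3-benzodioxol-5-yl)-5-hydroxy-3,7-bis(methoxymethoxy)chromen-4-one | COCOc1cc(O)c2c(=O)c(OCOC)c(-c3ccc4OC(c5ccccc5)(c5ccccc5)Oc4c3)oc2c1
F6 | step 2 | 2-(2,2-diphenyl-1,3-benzodioxol-5-yl)-3,7-bis(methoxymethoxy)-5-(prop-2-enyloxy)chromen-4-one | COCOc1cc(OCC=C)c2c(=O)c(OCOC)c(-c3ccc4OC(c5ccccc5)(c5ccccc5)Oc4c3)oc2c1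
F7 | step 2 | 2-(2,2-diphenyl-1,3-benzodioxol-5-yl)-5-hydroxy-3,7-bis(methoxymethoxy)-6-(prop-2-enyl)chromen-4-one | COCOc1cc2oc(-c3ccc4OC(c5ccccc5)(c5ccccc5)Oc4c3)c(OCOC)c(=O)c2c(O)c1CC=C
F8 | step 2 | 2-(2,2-diphenyl-1,3-benzodioxol-5-yl)-3,7-bis(methoxymethoxy)-6-(prop-2-enyl)-5-(prop-2-enyloxy)chromen-4-one | COCOc1cc2oc(-c3ccc4OC(c5ccccc5)(c5ccccc5)Oc4c3)c(OCOC)c(=O)c2c(OCC=C)c1CC=C
F9 | step 2 | 2-(2,2-diphenyl-1,3-benzodioxol-5-yl)-5-hydroxy-3,7-bis(methoxymethoxy)-6,8-bis(prop-2-enyl)chromen-4-one | C=CCc1c(OCOC)c(CC=C)c2oc(-c3ccc4OC(c5ccccc5)(c5ccccc5)Oc4c3)c(OCOC)c(=O)c2c1O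
F10 | step 9 | 3,7-bis[tert-butyl(dimethyl)silyloxy]-2-[3,4-bis[tert-butyl(dimethyl)silyloxy]phenyl]-5-hydroxy-6,8-bis(prop-2-enyl)chromen-4-one | C=CCc1c(O[Si](C)(C)C(C)(C)C)c(CC=C)c2oc(-c3ccc(O[Si](C)(C)C(C)(C)C)c(O[Si](C)(C)C(C)(C)C)c3)c(O[Si](C)(C)C(C)(C)C)c(=O)c2c1O
F11 | step 9 | 3,7-bis[tert-butyl(dimethyl)silyloxy]-2-[3,4-bis[tert-butyl(dimethyl)silyloxy]phenyl]-5-hydroxy-6,8-bis(3-methylbut-2-enyl)chromen-4-one | CC(C)=CCc1c(O[Si](C)(C)C(C)(C)C)c(CC=C(C)C)c2oc(-c3ccc(O[Si](C)(C)C(C)(C)C)c(O[Si](C)(C)C(C)(C)C)c3)c(O[Si](C)(C)C(C)(C)C)c(=O)c2c1O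
A1 | alternative 1 | 2-[4,5-bis(trimethylsilyloxy)cyclohexa-1,4-dien-1-yl]-3,5,7-tris(methoxymethoxy)-6,8-bis(3-methylbut-2-enyl)chromen-4-one | C[Si](C)(C)OC1=C(O[Si](C)(C)C)CC(c2oc3c(CC=C(C)C)c(OCOC)c(CC=C(C)C)c(OCOC)c3c(=O)c2OCOC)=CC1
A2 | alternative 1 | 2-ethynyl-3,5,7-tris(methoxymethoxy)-6,8-bis(3-methylbut-2-enyl)chromen-4-one | C#Cc1oc2c(CC=C(C)C)c(OCOC)c(CC=C(C)C)c(OCOC)c2c(=O)c1OCOC
A3 | alternative 1 | 2,3-bis(trimethylsilyloxy)buta-1,3-diene | C=C(O[Si](C)(C)C)C(=C)O[Si](C)(C)C
A4 | alternative 2 | 2-(methoxymethoxy)-1-[2,4,6-trihydroxy-3,5-bis(3-methylbut-2-enyl)phenyl]ethanone | COCOCC(=O)c1c(O)c(CC=C(C)C)c(O)c(CC=C(C)C)c1O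
A5 | alternative 2 | 4-hydroxy-6-[3-(methoxymethoxy)-2-oxopropyl]-3,5-bis(3-methylbut-2-enyl)pyran-2-one | COCOCC(=O)Cc1oc(=O)c(CC=C(C)C)c(O)c1CC=C(C)C
A6 | alternative 3 | 2-[3,4-bis(methoxymethoxy)phenyl]-5,7-bis(methoxymethoxy)-6,8-bis(3-methylbut-2-enyl)chromen-4-one | COCOc1ccc(-c2cc(=O)c3c(OCOC)c(CC=C(C)C)c(OCOC)c(CC=C(C)C)c3o2)cc1OCOC
A7 | alternative 3 | [3,5-bis(methoxymethoxy)-2,4-bis(3-methylbut-2-enyl)-6-[(triphenylphosphoranylidene)acetyl]phenyl] 3,4-bis(methoxymethoxy)benzoate | COCOc1ccc(C(=O)Oc2c(CC=C(C)C)c(OCOC)c(CC=C(C)C)c(OCOC)c2C(=O)C=P(c2ccccc2)(c2ccccc2)c2ccccc2)cc1OCOC
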